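**Retrosynthetic overview**
1. Target ⇐ selective 6‑O‑acetylation of a 3,6,8‑triol; its 2‑substituted butadiene comes from the carbonyl of a δ‑lactone (vinyl addition, then methylenation).
2. δ‑Lactone 3,6‑diol ⇐ borane reduction of the C‑3 ketone and hydroboration of the Δ5 olefin (sets C‑3, H‑5, O‑6), after deconjugative gem‑dimethylation at C‑4 of a ring‑A enone.
3. cis‑δ‑Lactone ⇐ capture of the tertiary C‑8 cation (from the CH3MgBr adduct of an 8‑ketone) by the ester on the C‑9 chain; this sets C‑8.
4. Key step: one‑carbon expansion of the cyclopentane of a (Z)‑alkylidene hydrindenone by 1,2‑shift of the quaternary C‑10 from C‑8 to C‑9 (oxidative semipinacol with trivalent iodine); this makes ring B and sets C‑9.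
5. Hydrindenone ⇐ 2‑methylcyclopentane‑1,3‑dione + but‑3‑en‑2‑one (D‑proline aldol); chain ⇐ 4‑bromobutanoic acid (Wittig). Ring order: cyclopentane (given), ring A (aldol), ring B (expansion of the cyclopentane), a temporary lactone ring (opened at the end).

Assumption: the SMILES is taken literally (C‑9 chain and 8‑OH cis to each other and trans to the C‑10 methyl); labdane numbering is used for all bicyclic compounds (before the ring expansion C‑8 is bonded directly to C‑10 and C‑9 is exocyclic), and the SMILES strings are authoritative for configuration.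

**Route**

Step 1
Reactants: 1 4-bromobutanoic acid
Product: 2 (3-carboxypropyl)triphenylphosphonium bromide
Conditions: PPh3 (1.05 equiv), MeCN, reflux, 48 h
Reagents that add atoms: triphenylphosphine, c1ccc(cc1)P(c1ccccc1)c1ccccc1
Why: SN2 quaternisation of the phosphine by the primary bromide (phosphonium salt formation), the salt crystallising from the medium.

Step 2
Reactants: 3 2-methylcyclopentane-1,3-dione; 4 but-3-en-2-one
Product: 7 (7aR)-7a-methyl-2,3,7,7a-tetrahydro-1H-indene-1,5(6H)-dione, via triketone 5 (not isolated), via aldol ketol 6 (not isolated)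
Conditions: 4 (1.4 equiv), AcOH (cat.), H2O, 70 °C; solvent exchanged for DMF, D-proline (3 mol%), 20 °C, 24 h; then H2SO4 (cat.), 95 °C
Reagents that add atoms: none
Why: Michael addition, then the Hajos–Parrish–Eder–Sauer–Wiechert aldol, in which the D-proline enamine attacks one of the two enantiotopic ring carbonyls through a carboxylic-acid-bound chair transition state and sets the (R) quaternary centre (C-10), and acid dehydration closes ring A as the enone.

Step 3
Reactants: 7 (R)-Hajos–Parrish ketone; 2 (3-carboxypropyl)triphenylphosphonium bromide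
Product: 9 methyl (4Z)-4-[(7aS)-7a-methyl-5-oxo-2,3,5,6,7,7a-hexahydro-1H-inden-1-ylidene]butanoate, via carboxylic acid 8 (not isolated)
Conditions: 2 (2.5 equiv), KOtBu (5.2 equiv), THF, 0 °C → reflux; aq. HCl; crude acid, MeI, K2CO3, DMF, 20 °C
Reagents that add atoms: iodomethane, CI
Why: Wittig olefination in which the excess basic ylide first turns the enone into its inert dienolate and then olefinates the saturated cyclopentanone from the face opposite the angular methyl to give the Z alkene (chain syn to C-10, as in the ethylidenation of 17-oxo steroids), followed by SN2 esterification of the carboxylate.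

Step 4
Reactants: 9 methyl (Z)-alkylidene ester
Product: 10 methyl 3-[(1R,8aS)-8a-methyl-2,6-dioxo-1,2,3,4,6,7,8,8a-octahydronaphthalen-1-yl]propanoate
Conditions: PhI(OH)OTs (1.2 equiv), MeOH–H2O 95:5, −20 → 20 °C, 2 h; NaHCO3 work-up
Reagents that add atoms: water, O
Why: Proposed new method: a stereospecific oxidative semipinacol ring expansion by trivalent iodine on a fully aliphatic, trisubstituted (Z)-alkylidenecyclopentane, in which electrophilic PhI(OH)+ adds to the exocyclic olefin (the enone olefin is too electron-poor) from the face opposite the angular methyl, solvent captures the tertiary C-8 cation in the Markovnikov sense, and the C-8–C-10 bond, placed anti-periplanar to the C-9–I bond of the alkyl-λ3-iodane, migrates to C-9 with inversion as PhI leaves while the oxygen lone pair turns C-8 into the ketone, the quaternary C-10 migrating in preference to CH2-7 as in the D-homoannulation of 17-hydroxy-20-substituted pregnanes, so that Z geometry plus anti-methyl attack put the C-9 chain trans to the C-10 methyl; the closest known reactions are the oxidative ring expansion of methylene- and benzylidene-cycloalkanes with PhI(OH)OTs or thallium trinitrate and the semipinacol (Tiffeneau–Demjanov-type) shift of 2-sulfonyloxy tertiary alcohols, and what is new is the substrate class (non-benzylic trisubstituted olefin, two competing migrating carbons, a defined stereocentre created next to a quaternary carbon).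

Step 5
Reactants: 10 ring-expanded enedione ester
Product: 12 enone δ-lactone (O-8 bonded to the C-13 carbonyl), via tertiary alcohol 11 (not isolated)
Conditions: MeMgBr (1.2 equiv), PhMe–Et2O, −78 °C; then CF3CO2H (10 equiv), 0 → 20 °C
Reagents that add atoms: methylmagnesium bromide, C[Mg]Br
Why: Grignard 1,2-addition to the saturated ketone (more electrophilic than the vinylogous enone carbonyl or the ester at −78 °C) and then acid-induced SN1 lactonisation, in which the tertiary C-8 cation can be reached by the ester of the axial C-9 chain only from the face of that chain, so the cis-fused δ-lactone fixes C-8 (oxygen trans and CH3 cis to the C-10 methyl) whichever face the Grignard reagent attacked.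

Step 6
Reactants: 12 enone δ-lactone
Product: 13 4,4-dimethyl-3-oxo-Δ5 δ-lactone
Conditions: KOtBu (3.5 equiv), tBuOH–THF, 20 °C; MeI (8 equiv)
Reagents that add atoms: iodomethane, CI
Why: Deconjugative α,α-dimethylation: KOtBu forms the extended dienolate by γ-deprotonation at C-6, which is methylated twice at C-4 and leaves the C-5=C-6 olefin, the lactone α-CH2 being about five pK units less acidic.

Step 7
Reactants: 13 4,4-dimethyl-3-oxo-Δ5 δ-lactone
Product: 15 3,6-diol δ-lactone, via borane adduct 14 (not isolated)
Conditions: BH3·SMe2 (4 equiv), THF, 0 → 20 °C, 16 h; then H2O2 (30%), aq. NaHCO3, 0 → 20 °C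
Reagents that add atoms: hydrogen peroxide, OO; borane–dimethyl sulfide (boron only in intermediate 14), [BH3-][S+](C)C
Why: Borane first reduces the C-3 ketone by axial hydride delivery (the equatorial approach is blocked by the axial C-4 methyl) to the equatorial 3-OH cis to the C-10 methyl, then hydroborates the Δ5 olefin syn and anti-Markovnikov from the face opposite the C-10 and axial C-4 methyls, and stereoretentive oxidation leaves H-5 and the equatorial 6-OH both trans to the C-10 methyl (trans-decalin).

Step 8
Reactants: 15 3,6-diol δ-lactone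
Product: 16 3,6,8-triol vinyl ketone (C-9 chain CH2CH2C(=O)CH=CH2)
Conditions: CH2=CHMgBr (4 equiv), THF, −78 → −40 °C; aq. NH4Cl
Reagents that add atoms: vinylmagnesium bromide, C=C[Mg]Br
Why: Grignard addition to the lactone stops at the tetrahedral magnesium hemiketalate at low temperature (two further equivalents only deprotonate the secondary hydroxyls), so work-up releases the vinyl ketone and the free tertiary 8-OH.

Step 9
Reactants: 16 triol vinyl ketone
Product: 17 3,6,8-triol with the 13(16),14-diene chain
Conditions: Ph3PCH3Br (6 equiv), KOtBu (5.5 equiv), THF, 0 → 40 °C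
Reagents that add atoms: methyltriphenylphosphonium bromide, C[P+](c1ccccc1)(c1ccccc1)c1ccccc1.[Br-]
Why: Wittig methylenation of the ketone carbonyl gives the 2-substituted buta-1,3-diene, the three alkoxides being spectators.

Step 10
Reactants: 17 triol diene
Product: 20 target, via 3-O-triethylsilyl ether 18 (not isolated), via 3-O-silyl 6-acetate 19 (not isolated)
Conditions: Et3SiCl (1.1 equiv), imidazole, CH2Cl2, −40 °C; then Ac2O, Et3N, DMAP (cat.), 20–40 °C; then HF·pyridine, THF, 0 °C
Reagents that add atoms: acetic anhydride, CC(=O)OC(C)=O; chlorotriethylsilane (silicon only in intermediates 18 and 19), CC[Si](Cl)(CC)CC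
Why: One-pot transient protection: the equatorial 3-OH (one quaternary neighbour) is silylated faster than the 6-OH (flanked by C-5 and buttressed by the equatorial C-4 methyl) and the tertiary 8-OH, DMAP-catalysed acylation then takes the only free secondary hydroxyl, and fluoride removes the silyl ether without touching the acetate or the diene.

**Compound list**
1 | 4-bromobutanoic acid | OC(=O)CCCBr | starting material
2 | (3-carboxypropyl)triphenylphosphonium bromide | OC(=O)CCC[P+](c1ccccc1)(c1ccccc1)c1ccccc1.[Br-] | intermediate
3 | 2-methylcyclopentane-1,3-dione | CC1C(=O)CCC1=O | starting material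
4 | but-3-en-2-one (methyl vinyl ketone) | CC(=O)C=C | starting material
5 | 2-methyl-2-(3-oxobutyl)cyclopentane-1,3-dione | CC(=O)CCC1(C)C(=O)CCC1=O | intermediate
6 | (3aR,7aR)-3a-hydroxy-7a-methylhexahydro-1H-indene-1,5(6H)-dione (cis-fused ketol) | O=C1[C@]2(C)CCC(=O)C[C@]2(O)CC1 | intermediate
7 | (7aR)-7a-methyl-2,3,7,7a-tetrahydro-1H-indene-1,5(6H)-dione ((R)-Hajos–Parrish ketone) | O=C1[C@]2(C)CCC(=O)C=C2CC1 | intermediate
8 | (4Z)-4-[(7aS)-7a-methyl-5-oxo-2,3,5,6,7,7a-hexahydro-1H-inden-1-ylidene]butanoic acid (chain syn to the quaternary carbon; same spatial arrangement at that carbon as in 7) | OC(=O)CC/C=C1\[C@]2(C)CCC(=O)C=C2CC1 | intermediate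
9 | methyl ester of 8 | COC(=O)CC/C=C1\[C@]2(C)CCC(=O)C=C2CC1 | intermediate
10 | methyl 3-[(1R,8aS)-8a-methyl-2,6-dioxo-1,2,3,4,6,7,8,8a-octahydronaphthalen-1-yl]propanoate (8-ketone, ring-A enone, C-9 chain trans to the C-10 methyl) | COC(=O)CC[C@@H]1[C@]2(C)CCC(=O)C=C2CCC1=O | intermediate
11 | tertiary alcohol from CH3MgBr addition at C-8 of 10, drawn as the expected major epimer (8-OH cis to the C-10 methyl) | COC(=O)CC[C@@H]1[C@]2(C)CCC(=O)C=C2CC[C@@]1(C)O | intermediate
12 | enone δ-lactone: six-membered lactone C-13(=O)–C-12–C-11–C-9–C-8–O, ring-A 3-oxo-Δ4 enone, O-8 and C-11 trans to the C-10 methyl, 8-CH3 cis to it | O=C1CC[C@@H]2[C@]3(C)CCC(=O)C=C3CC[C@]2(C)O1 | intermediate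
13 | 12 with gem-dimethyl at C-4 and the olefin at C-5=C-6 | O=C1CC[C@@H]2[C@]3(C)CCC(=O)C(C)(C)C3=CC[C@]2(C)O1 | intermediate
14 | borane adduct of 13: C-3 as CH–OBH2 (oxygen cis to the C-10 methyl), BH2 on C-6, H-5 and B-6 trans to the C-10 methyl | O=C1CC[C@@H]2[C@]3(C)CC[C@@H](OB)C(C)(C)[C@H]3[C@H](B)C[C@]2(C)O1 | intermediate
15 | 3,6-diol δ-lactone: 3-OH cis to the C-10 methyl, H-5 and 6-OH trans to it, lactone as in 12 | O=C1CC[C@@H]2[C@]3(C)CC[C@@H](O)C(C)(C)[C@H]3[C@H](O)C[C@]2(C)O1 | intermediate
16 | 3,6,8-triol with the C-9 chain CH2CH2C(=O)CH=CH2 (can close reversibly onto the ketone through the 8-OH) | C=CC(=O)CC[C@@H]1[C@]2(C)CC[C@@H](O)C(C)(C)[C@H]2[C@H](O)C[C@]1(C)O | intermediate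
17 | 3,6,8-triol with the 13(16),14-diene chain (deacetyl target) | C=CC(=C)CC[C@@H]1[C@]2(C)CC[C@@H](O)C(C)(C)[C@H]2[C@H](O)C[C@]1(C)O | intermediate
18 | 3-O-triethylsilyl ether of 17 | C=CC(=C)CC[C@@H]1[C@]2(C)CC[C@@H](O[Si](CC)(CC)CC)C(C)(C)[C@H]2[C@H](O)C[C@]1(C)O | intermediate
19 | 6-O-acetate of 18 | C=CC(=C)CC[C@@H]1[C@]2(C)CC[C@@H](O[Si](CC)(CC)CC)C(C)(C)[C@H]2[C@H](OC(C)=O)C[C@]1(C)O | intermediate
20 | CNP0351600.2: 6-acetoxy-3,8-dihydroxy-labda-13(16),14-diene skeleton with (3R,5S,6R,8S,9R,10R) configuration | C=CC(=C)CC[C@@H]1[C@]2(C)CC[C@@H](O)C(C)(C)[C@H]2[C@H](OC(C)=O)C[C@]1(C)O | target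

**Step count and risks**
Total steps: 10. Longest linear sequence: 9 (steps 2 to 10, from 3 and 4 to 20); step 1 is a one-step branch that joins at step 3.

Three steps most likely to fail:

Step 4 (the new reaction). It may give 1,2-dimethoxylation, migration of CH2-7 instead of C-10, participation of the ester, or acid epimerisation at C-9. The fallback uses known chemistry, sets out from 9 and returns at 10. OsO4 (2 mol%) with N-methylmorpholine N-oxide in acetone–water dihydroxylates the exocyclic olefin from the face opposite the angular methyl to give the 8,9-diol ester F1. MsCl, Et3N, CH2Cl2, −20 °C sulfonylates only the secondary hydroxyl to give the hydroxy mesylate F2. KOtBu (1.05 equiv), THF, 0 °C then drives the alkoxide-triggered semipinacol rearrangement (C-10 shifts anti to the mesylate with inversion at C-9, the D-homoannulation type known from 17-hydroxy-20-sulfonyloxy steroids). This gives 10 with the same C-9 configuration, because the leaving group sits on the same face as the iodane of the main route.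

Step 5. The Grignard reagent may also attack the enone, and the acid stage may give olefin mixtures. The fallback sets out from 10 and returns at 12. Wittig methylenation (Ph3PCH3Br, KOtBu, THF; the enone is shielded as its dienolate) gives the exocyclic methylene keto ester F3. CF3SO3H (5 mol%), CH2Cl2, −20 °C protonates the 1,1-disubstituted olefin to the same tertiary C-8 cation, which the ester captures to give 12.

Step 7. Borane may reduce the δ-lactone before the hindered olefin has reacted (its reacting face carries the axial C-11). The fallback sets out from 11 and returns at 15. Compound 11 is isolated after an NH4Cl quench of the Grignard addition (no acid). Deconjugative methylation (KOtBu, MeI) gives the hydroxy ester F4. BH3·SMe2 then H2O2/NaHCO3 gives the triol ester F5; an open-chain methyl ester is reduced by borane far more slowly than a lactone. TsOH·H2O (10 mol%), toluene, 40 °C then closes the lactone by the same cation capture to give 15.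

Further compounds
F1 | step 4 | methyl 4-hydroxy-4-[1-hydroxy-7a-methyl-5-oxo-2,3,5,6,7,7a-hexahydro-1H-inden-1-yl]butanoate (8,9-diol, both hydroxyls on the face opposite the angular methyl) | COC(=O)CC[C@@H](O)[C@@]1(O)[C@]2(C)CCC(=O)C=C2CC1
F2 | step 4 | 9-O-methanesulfonate of F1 | COC(=O)CC[C@@H](OS(C)(=O)=O)[C@@]1(O)[C@]2(C)CCC(=O)C=C2CC1
F3 | step 5 | methyl 3-[8a-methyl-2-methylidene-6-oxo-1,2,3,4,6,7,8,8a-octahydronaphthalen-1-yl]propanoate (chain trans to the angular methyl) | COC(=O)CC[C@@H]1[C@]2(C)CCC(=O)C=C2CCC1=C
F4 | step 7 | 11 with gem-dimethyl at C-4 and the olefin at C-5=C-6 (4,4-dimethyl-3-oxo-Δ5 hydroxy ester, 8-OH cis to the C-10 methyl) | COC(=O)CC[C@@H]1[C@]2(C)CCC(=O)C(C)(C)C2=CC[C@@]1(C)O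
F5 | step 7 | 3,6,8-triol methyl ester (3-OH cis to the C-10 methyl, H-5 and 6-OH trans, 8-OH cis) | COC(=O)CC[C@@H]1[C@]2(C)CC[C@@H](O)C(C)(C)[C@H]2[C@H](O)C[C@@]1(C)O
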